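**Plan**

1. Retrosynthesis: the O1–C2 bond of the pyran ring is cut first, giving a ring-open, racemic (E)-2-hydroxystyryl tertiary carbinol. Next comes C4–C4a (Heck: 5-iodo-2,4-dihydroxyacetophenone + terminal alkene), then the cinnamate C=C (vanillin + malonic half-ester), the malonate ester C–O and the vinyl–carbinol C–C bond (hydroxyacetone + vinyl Grignard).
2. Forward: the C5 diol is made, acylated and condensed to the ferulate. The chain is joined to the purchased benzene ring by a Heck reaction. The pyran ring, the only ring that is built, is closed in the last step, and no protecting group is used.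
3. Enabling feature: O1 sits on C8a, ortho to C4a, and the 7-OH is para to C4a. Loss of the C2 hydroxyl therefore gives a cation delocalised over C2–C3–C4 into the arene, a protonated vinyl ortho-quinone methide, whose six atoms O1–C8a–C4a–C4–C3–C2 close to the 2H-chromene.
4. Stereochemistry: the single stereocentre C2 (R) is created in that ring closure, from the racemic carbinol through an achiral cation under control of a chiral Brønsted acid (enantioconvergent). The ferulate (E)-alkene comes from the Knoevenagel–Doebner step.
5. The linear 6-acetyl-7-hydroxy pattern is fixed by the position of the C–I bond before the cyclisation.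

Key step: step 6

Remark on the chemistry: C2 of the target is (R) (O1 > CH2O > C3 > CH3). The sense of induction of the chiral acid cannot be predicted for this dialkyl carbinol, so the (R)-catalyst is written and is exchanged for its antipode if a test run shows the opposite sense. Compounds 3, 5, 7, 8 and 11 are racemic.

**Route**

Step 1
Reactants: 1 hydroxyacetone; 2 vinylmagnesium bromide
Product: 3 rac-2-methylbut-3-ene-1,2-diol
Conditions: 2 (2.5 equiv), THF, −20 °C → rt; aq NH4Cl
Reagents that add atoms: none
Why: Grignard 1,2-addition to the ketone, with one equivalent of 2 consumed by the free hydroxyl, should give the tertiary allylic carbinol as a racemate, which is all the later enantioconvergent ring closure needs.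

Step 2
Reactants: 3 rac-2-methylbut-3-ene-1,2-diol; 4 Meldrum's acid
Product: 5 rac-3-[(2-hydroxy-2-methylbut-3-en-1-yl)oxy]-3-oxopropanoic acid
Conditions: toluene, 90 °C; used crude
Reagents that add atoms: none
Why: Alcoholysis of Meldrum's acid with loss of acetone is a standard route to malonic half-esters and should be selective for the primary hydroxyl over the hindered tertiary allylic one.

Step 3
Reactants: 5 rac-3-[(2-hydroxy-2-methylbut-3-en-1-yl)oxy]-3-oxopropanoic acid; 6 vanillin
Product: 8 rac-2-hydroxy-2-methylbut-3-en-1-yl (E)-3-(4-hydroxy-3-methoxyphenyl)prop-2-enoate, via arylidene malonic half-ester 7 (not isolated)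
Conditions: pyridine, piperidine (cat.), 50 °C
Reagents that add atoms: none
Why: In the Knoevenagel–Doebner condensation the arylidene half-ester 7 decarboxylates in pyridine to the (E)-cinnamate, so the ferulate should be installed without protecting the phenol and without touching the tertiary allylic alcohol.

Step 4
Reactants: 9 1-(2,4-dihydroxyphenyl)ethanone
Product: 10 1-(2,4-dihydroxy-5-iodophenyl)ethanone
Conditions: ICl (1.0 equiv), AcOH, rt; crystallisation from any 3-iodo isomer
Reagents that add atoms: iodine monochloride, ClI
Why: Electrophilic aromatic iodination under acidic, non-phenoxide conditions should favour C5 (ortho to the free 4-OH, para to the chelated 2-OH, less hindered than C3), and this C–I bond fixes the linear 6-acetyl-7-hydroxy pattern of the chromene.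

Step 5
Reactants: 10 1-(2,4-dihydroxy-5-iodophenyl)ethanone; 8 rac-2-hydroxy-2-methylbut-3-en-1-yl (E)-3-(4-hydroxy-3-methoxyphenyl)prop-2-enoate
Product: 11 rac-(E)-4-(5-acetyl-2,4-dihydroxyphenyl)-2-hydroxy-2-methylbut-3-en-1-yl (E)-3-(4-hydroxy-3-methoxyphenyl)prop-2-enoate
Conditions: Pd(OAc)2 (5 mol %), n-Bu4NCl, NaHCO3, DMF, 60 °C; Et3N-deactivated silica
Reagents that add atoms: none
Why: In this Mizoroki–Heck reaction (Jeffery conditions) the aryl group should add to the unsubstituted terminus of the monosubstituted alkene and syn β-hydride elimination should give the (E)-styrene, while the tertiary carbinol has no carbinol hydrogen to be lost and the weakly basic medium keeps the acid-labile 2-hydroxystyryl carbinol from ionising.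

Step 6
Reactants: 11 rac-(E)-4-(5-acetyl-2,4-dihydroxyphenyl)-2-hydroxy-2-methylbut-3-en-1-yl (E)-3-(4-hydroxy-3-methoxyphenyl)prop-2-enoate
Product: 13 [(2R)-6-acetyl-7-hydroxy-2-methyl-2H-chromen-2-yl]methyl (E)-3-(4-hydroxy-3-methoxyphenyl)prop-2-enoate, via allyl cation ion pair 12 (not isolated)
Conditions: (R)-3,3'-bis(2,4,6-triisopropylphenyl)-BINOL N-triflylphosphoramide (10 mol %), toluene–CH2Cl2, −40 °C, dark; Et3N quench
Reagents that add atoms: none
Why: Proposed new method: the strong chiral acid protonates the tertiary allylic hydroxyl of either enantiomer of 11 and water leaves, giving one achiral delocalised cation 12 (the O-protonated vinyl ortho-quinone methide O1=C8a–C4a=C4–C3=C2, further stabilised by the para 7-OH) as a contact ion pair with the chiral phosphoramide anion. Rotation about C3–C4, now essentially a single bond, brings O1 over C2, and the pyran ring closes in a 6-endo mode (attack of the phenolic oxygen on the distal allyl terminus, equivalent to a disrotatory oxa-6π electrocyclisation) with return of aromaticity. The closest known reaction type is the chiral N-triflylphosphoramide-catalysed intramolecular allylic substitution of (E)-2-hydroxycinnamyl tertiary alcohols to 2-aryl-2-methyl-2H-chromenes, supported by confined-acid asymmetric hydroalkoxylation that builds dialkyl tertiary ether centres; what is new is a carbinol carbon carrying two alkyl groups, methyl and acyloxymethyl. The C2 stereocentre is under catalyst control: the anion is hydrogen-bonded to the attacking phenol OH and must deliver O1 to the face of the C2 terminus that gives R, reading the difference in size and polarity between methyl and the CH2O-acyl arm. The step needs enantioconvergence, which the common planar cation supplies, chemoselectivity for O1, which is secured because only the hydroxyl ortho to the side chain can reach C2 in a six-membered array while the 7-OH is locked by its hydrogen bond to the acetyl group, and suppression of the uncatalysed racemic closure of the free quinone methide, for which low temperature and a weakly polar medium are chosen. Placing the step last means that the 2H-chromene, which can racemise by reversible oxa-6π ring opening on heating or irradiation, is never heated afterwards.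

**Compound list**

1 | hydroxyacetone (1-hydroxypropan-2-one) | CC(=O)CO | starting material
2 | vinylmagnesium bromide | C=C[Mg]Br | starting material
3 | rac-2-methylbut-3-ene-1,2-diol | C=CC(C)(O)CO | intermediate
4 | Meldrum's acid (2,2-dimethyl-1,3-dioxane-4,6-dione) | CC1(C)OC(=O)CC(=O)O1 | starting material
5 | rac-3-[(2-hydroxy-2-methylbut-3-en-1-yl)oxy]-3-oxopropanoic acid | C=CC(C)(O)COC(=O)CC(=O)O | intermediate
6 | vanillin (4-hydroxy-3-methoxybenzaldehyde) | COc1cc(C=O)ccc1O | starting material
7 | arylidene malonic half-ester: rac-2-[(4-hydroxy-3-methoxyphenyl)methylidene]propanedioic acid mono(2-hydroxy-2-methylbut-3-en-1-yl) ester, alkene geometry not defined | COc1cc(C=C(C(=O)O)C(=O)OCC(C)(O)C=C)ccc1O | intermediate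
8 | rac-2-hydroxy-2-methylbut-3-en-1-yl (E)-3-(4-hydroxy-3-methoxyphenyl)prop-2-enoate | COc1cc(/C=C/C(=O)OCC(C)(O)C=C)ccc1O | intermediate
9 | 1-(2,4-dihydroxyphenyl)ethanone (2,4-dihydroxyacetophenone) | CC(=O)c1ccc(O)cc1O | starting material
10 | 1-(2,4-dihydroxy-5-iodophenyl)ethanone | CC(=O)c1cc(I)c(O)cc1O | intermediate
11 | rac-(E)-4-(5-acetyl-2,4-dihydroxyphenyl)-2-hydroxy-2-methylbut-3-en-1-yl (E)-3-(4-hydroxy-3-methoxyphenyl)prop-2-enoate | COc1cc(/C=C/C(=O)OCC(C)(O)/C=C/c2cc(C(C)=O)c(O)cc2O)ccc1O | intermediate
12 | allyl cation of the ion pair with the catalyst anion, drawn as the tertiary-cation resonance form of the O-protonated vinyl ortho-quinone methide | COc1cc(/C=C/C(=O)OC[C+](C)/C=C/c2cc(C(C)=O)c(O)cc2O)ccc1O | intermediate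
13 | [(2R)-6-acetyl-7-hydroxy-2-methyl-2H-chromen-2-yl]methyl (E)-3-(4-hydroxy-3-methoxyphenyl)prop-2-enoate | COc1cc(/C=C/C(=O)OC[C@@]2(C)C=Cc3cc(C(C)=O)c(O)cc3O2)ccc1O | target

**Step count and risks**

Total steps: 6. Longest linear sequence: 5 (steps 1, 2, 3, 5, 6).

Steps most likely to fail:

1. Step 6. The catalyst may discriminate poorly between the methyl and acyloxymethyl faces of the cation, or the uncatalysed closure of the free quinone methide may compete, so that the enantiomeric purity is low. Proton loss from the cation to a diene is a further risk.
Fallback (known chemistry), setting out from 10 and coming back to the route at 13. Suzuki–Miyaura coupling of 10 with potassium vinyltrifluoroborate (PdCl2(dppf), Cs2CO3, THF–H2O, 70 °C) should give 1-(2,4-dihydroxy-5-vinylphenyl)ethanone F1. Palladium-catalysed dynamic kinetic asymmetric allylic etherification of racemic 2-methyl-2-vinyloxirane with the acidic, non-chelated 4-OH of F1 (Pd2(dba)3·CHCl3, DACH-naphthyl Trost ligand in the antipode that gives R, CH2Cl2, rt) should set the quaternary centre intermolecularly and give (R)-1-[2-hydroxy-4-[(1-hydroxy-2-methylbut-3-en-2-yl)oxy]-5-vinylphenyl]ethanone F2. Ring-closing metathesis (Grubbs II, CH2Cl2, 40 °C) then closes the same pyran ring at C3=C4 without touching C2 and should give (R)-1-[7-hydroxy-2-(hydroxymethyl)-2-methyl-2H-chromen-6-yl]ethanone F3. Carbodiimide esterification with commercial (E)-4-acetoxy-3-methoxycinnamic acid (EDC·HCl, DMAP, CH2Cl2, 0 °C → rt) should give [(2R)-6-acetyl-7-hydroxy-2-methyl-2H-chromen-2-yl]methyl (E)-3-(4-acetoxy-3-methoxyphenyl)prop-2-enoate F4. Pyrrolidine (CH2Cl2, 0 °C) should remove the aryl acetate selectively and return the route at 13. No step after the metathesis is heated.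

2. Step 5. The product may ionise and close to racemic chromene under thermal or Pd(II) promotion during the coupling, or the free ortho-iodophenol may inhibit the catalyst by chelation.
Fallback, setting out from 8 and coming back at 11. Cross-metathesis of 8 with vinylboronic acid pinacol ester (Hoveyda–Grubbs II, CH2Cl2, 40 °C) should give rac-2-hydroxy-2-methyl-4-(4,4,5,5-tetramethyl-1,3,2-dioxaborolan-2-yl)but-3-en-1-yl (E)-3-(4-hydroxy-3-methoxyphenyl)prop-2-enoate F5 as the (E)-alkenylboronate. Suzuki–Miyaura coupling of F5 with 10 (Pd(dppf)Cl2, K3PO4, THF–H2O, 40 °C) joins the same C4–C4a bond at lower temperature and returns the route at 11.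

3. Step 4. Iodination may be poorly regioselective (C3 against C5) or may run on to the 3,5-diiodide, which would put the side chain at the wrong ring position.
Fallback, replacing starting material 9 and coming back at 10. Commercial 4-iodoresorcinol (Oc1ccc(I)c(O)c1) is C-acetylated under Nencki/Friedel–Crafts conditions (AcOH, BF3·OEt2, 80 °C). The only activated free position that is not flanked by both hydroxyls is C6, so the acetyl group should enter there and give 10 with the regiochemistry fixed by the starting material. This fallback makes no compound outside the list (F0).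

**Further compounds**

F1 | step 6 | 1-(2,4-dihydroxy-5-vinylphenyl)ethanone | CC(=O)c1cc(C=C)c(O)cc1O
F2 | step 6 | (R)-1-[2-hydroxy-4-[(1-hydroxy-2-methylbut-3-en-2-yl)oxy]-5-vinylphenyl]ethanone | OC[C@@](C)(C=C)Oc1cc(O)c(C(C)=O)cc1C=C
F3 | step 6 | (R)-1-[7-hydroxy-2-(hydroxymethyl)-2-methyl-2H-chromen-6-yl]ethanone | OC[C@@]1(C)C=Cc2cc(C(C)=O)c(O)cc2O1
F4 | step 6 | [(2R)-6-acetyl-7-hydroxy-2-methyl-2H-chromen-2-yl]methyl (E)-3-(4-acetoxy-3-methoxyphenyl)prop-2-enoate | COc1cc(/C=C/C(=O)OC[C@@]2(C)C=Cc3cc(C(C)=O)c(O)cc3O2)ccc1OC(C)=O
F5 | step 5 | rac-2-hydroxy-2-methyl-4-(4,4,5,5-tetramethyl-1,3,2-dioxaborolan-2-yl)but-3-en-1-yl (E)-3-(4-hydroxy-3-methoxyphenyl)prop-2-enoate, (E)-alkenylboronate | COc1cc(/C=C/C(=O)OCC(C)(O)/C=C/B2OC(C)(C)C(C)(C)O2)ccc1O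
F0 | step 4 | none | none
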